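## Plan

1. Retrosynthetic cuts: the C6 ketone is unmasked last from a C7a methyl ketal and a C6 MOM enol ether. Before that, C5–OCH3 and C5–allyl go back to the C5 carbonyl of a quinone monoketal, and this to the C5 phenol. Then come O1–C7a (dihydrofuran ring), the C3 methyl (from CH2OH) and C2–C3 (aldol).
2. Forward: 5-hydroxyvanillin becomes an arylacetyl oxazolidinone, which a boron aldol joins to 3,4,5-trimethoxybenzaldehyde. The acyl carbon is reduced to the C3 methyl, the ring O1–C2–C3–C3a–C7a is closed oxidatively, and the six-membered ring is then dearomatised and functionalised at C5.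
3. Enabling feature: C7a, the arene carbon that must carry O1, is unsubstituted and para to the C5 oxygen. Oxidation of the C5 phenol places the positive charge on C7a, the C2 hydroxyl reaches it through a five-membered transition state, and the C7a hydrogen is lost on rearomatisation. The same C5 oxygen ends as the C5 methoxy group.
4. Stereochemistry: C2 (S) and C3 (S) come from the syn boron aldol under control of (4S)-4-benzyl-oxazolidinone and are not touched afterwards. C5 (R) comes from addition of the allyl nucleophile to the C5 carbonyl on the face opposite the C3 methyl group; this control is expected to be modest.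

Key step: step 12

Remark: dihydrobenzofuran numbering (O1, C2, C3, C3a, C4–C7, C7a) is used for all bicyclic compounds; in 17 the aryl carbon that becomes C7a is called C6′ (C1′ carries the side chain, C3′ the free OH). Compounds 21–23 are carried as both C7a epimers, because C7a becomes sp2 again in step 16.

## Route

Step 1
Reactants: 1 5-hydroxyvanillin (3,4-dihydroxy-5-methoxybenzaldehyde)
Product: 2 3-hydroxy-5-methoxy-4-(methoxymethoxy)benzaldehyde
Conditions: MOMCl (1.05 equiv), K2CO3 (1.1 equiv), acetone, 0 °C → rt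
Reagents that add atoms: chloromethyl methyl ether, COCCl
Why: Williamson-type O-alkylation in which one equivalent of weak base ionises only the 4-OH (para to the formyl group, the most acidic), so the MOM group should go on that oxygen, as in 4-O-selective alkylations of 3,4-dihydroxybenzaldehydes.

Step 2
Reactants: 2 3-hydroxy-5-methoxy-4-(methoxymethoxy)benzaldehyde
Product: 3 3-methoxy-4-(methoxymethoxy)-5-[(triisopropylsilyl)oxy]benzaldehyde
Conditions: TIPSCl, imidazole, DMF, rt
Reagents that add atoms: chlorotriisopropylsilane, CC(C)[Si](Cl)(C(C)C)C(C)C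
Why: imidazole-promoted silyl ether formation at the remaining phenol; TIPS should survive ylide, borane, boron-enolate and hydride conditions and is later removed by fluoride without loss of the MOM ether.

Step 3
Reactants: 3 3-methoxy-4-(methoxymethoxy)-5-[(triisopropylsilyl)oxy]benzaldehyde
Product: 4 5-ethenyl-1-methoxy-2-(methoxymethoxy)-3-[(triisopropylsilyl)oxy]benzene
Conditions: Ph3PCH3Br, KOt-Bu, THF, 0 °C → rt
Reagents that add atoms: methyltriphenylphosphonium bromide, C[P+](c1ccccc1)(c1ccccc1)c1ccccc1.[Br-]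
Why: Wittig methylenation of an aromatic aldehyde with a non-stabilised ylide.

Step 4
Reactants: 4 5-ethenyl-1-methoxy-2-(methoxymethoxy)-3-[(triisopropylsilyl)oxy]benzene
Product: 6 2-{3-methoxy-4-(methoxymethoxy)-5-[(triisopropylsilyl)oxy]phenyl}ethan-1-ol, via B-(2-arylethyl)-9-borabicyclo[3.3.1]nonane 5 (not isolated)
Conditions: 9-BBN, THF, 0 °C → rt; then 30% H2O2, aq NaOAc, 0 °C → rt
Reagents that add atoms: hydrogen peroxide, OO
Why: hydroboration–oxidation, in which 9-BBN adds anti-Markovnikov to the styrene and acetate-buffered peroxide converts C–B into C–OH without cleaving the aryl silyl ether.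

Step 5
Reactants: 6 2-{3-methoxy-4-(methoxymethoxy)-5-[(triisopropylsilyl)oxy]phenyl}ethan-1-ol
Product: 7 {3-methoxy-4-(methoxymethoxy)-5-[(triisopropylsilyl)oxy]phenyl}acetic acid
Conditions: TEMPO (20 mol%), PhI(OAc)2 (2.2 equiv), MeCN–H2O (1:1), rt
Reagents that add atoms: water, O
Why: TEMPO/PhI(OAc)2 oxidation of a primary alcohol in aqueous acetonitrile, which should run through the aldehyde hydrate to the carboxylic acid and leave the arene, MOM and silyl groups alone.

Step 6
Reactants: 7 {3-methoxy-4-(methoxymethoxy)-5-[(triisopropylsilyl)oxy]phenyl}acetic acid; 8 (4S)-4-benzyl-1,3-oxazolidin-2-one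
Product: 10 (4S)-4-benzyl-3-({3-methoxy-4-(methoxymethoxy)-5-[(triisopropylsilyl)oxy]phenyl}acetyl)-1,3-oxazolidin-2-one, via mixed pivalic anhydride 9 (not isolated)
Conditions: PivCl, Et3N, THF, −20 → 0 °C; then 8, LiCl, rt
Reagents that add atoms: none
Why: N-acylation of the oxazolidinone by a mixed pivalic anhydride under LiCl/Et3N activation, the mild standard route to such imides, which should avoid ketene formation from the arylacetyl unit.

Step 7
Reactants: 10 (4S)-4-benzyl-3-({3-methoxy-4-(methoxymethoxy)-5-[(triisopropylsilyl)oxy]phenyl}acetyl)-1,3-oxazolidin-2-one; 11 3,4,5-trimethoxybenzaldehyde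
Product: 13 (4S)-4-benzyl-3-[(2S,3S)-3-hydroxy-2-{3-methoxy-4-(methoxymethoxy)-5-[(triisopropylsilyl)oxy]phenyl}-3-(3,4,5-trimethoxyphenyl)propanoyl]-1,3-oxazolidin-2-one, via Z-dibutylboron enolate 12 (not isolated)
Conditions: Bu2BOTf, i-Pr2NEt, CH2Cl2, −78 → 0 °C; 11, −78 → 0 °C; then pH 7 buffer, MeOH, 30% H2O2, 0 °C
Reagents that add atoms: none
Why: Evans boron aldol, in which the Z-enolate reacts through a chair Zimmerman–Traxler transition state on the face opposite the auxiliary's benzyl group; this should give the 2,3-syn adduct and set both propanoyl centres (2S,3S), the later C3 and C2 of the benzofuran.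

Step 8
Reactants: 13 (4S)-4-benzyl-3-[(2S,3S)-3-hydroxy-2-{3-methoxy-4-(methoxymethoxy)-5-[(triisopropylsilyl)oxy]phenyl}-3-(3,4,5-trimethoxyphenyl)propanoyl]-1,3-oxazolidin-2-one
Product: 14 (1S,2R)-2-{3-methoxy-4-(methoxymethoxy)-5-[(triisopropylsilyl)oxy]phenyl}-1-(3,4,5-trimethoxyphenyl)propane-1,3-diol
Conditions: LiBH4, H2O (1 equiv), THF, 0 °C
Reagents that add atoms: none
Why: reductive cleavage of the imide by LiBH4 at the exocyclic carbonyl should release the auxiliary and give the 1,3-diol without epimerising the benzylic α-centre (the descriptor changes to 2R only through CIP priorities).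

Step 9
Reactants: 14 (1S,2R)-2-{3-methoxy-4-(methoxymethoxy)-5-[(triisopropylsilyl)oxy]phenyl}-1-(3,4,5-trimethoxyphenyl)propane-1,3-diol
Product: 15 (2R,3S)-3-hydroxy-2-{3-methoxy-4-(methoxymethoxy)-5-[(triisopropylsilyl)oxy]phenyl}-3-(3,4,5-trimethoxyphenyl)propyl 4-methylbenzenesulfonate
Conditions: TsCl (1.1 equiv), Et3N, DMAP (cat.), CH2Cl2, 0 °C
Reagents that add atoms: 4-methylbenzenesulfonyl chloride, Cc1ccc(cc1)S(Cl)(=O)=O
Why: selective sulfonylation of a 1,3-diol at the unhindered primary hydroxyl in preference to the secondary benzylic one.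

Step 10
Reactants: 15 (2R,3S)-3-hydroxy-2-{3-methoxy-4-(methoxymethoxy)-5-[(triisopropylsilyl)oxy]phenyl}-3-(3,4,5-trimethoxyphenyl)propyl 4-methylbenzenesulfonate
Product: 16 (1S,2S)-2-{3-methoxy-4-(methoxymethoxy)-5-[(triisopropylsilyl)oxy]phenyl}-1-(3,4,5-trimethoxyphenyl)propan-1-ol
Conditions: LiEt3BH, THF, 0 °C → rt
Reagents that add atoms: none
Why: hydride reduction of a primary tosylate (SN2 by LiEt3BH) should turn CH2OTs into the later C3 methyl group and leave both stereocentres untouched.

Step 11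
Reactants: 16 (1S,2S)-2-{3-methoxy-4-(methoxymethoxy)-5-[(triisopropylsilyl)oxy]phenyl}-1-(3,4,5-trimethoxyphenyl)propan-1-ol
Product: 17 (1S,2S)-2-[3-hydroxy-5-methoxy-4-(methoxymethoxy)phenyl]-1-(3,4,5-trimethoxyphenyl)propan-1-ol
Conditions: TBAF, AcOH, THF, 0 °C
Reagents that add atoms: none
Why: fluoride desilylation of the aryl silyl ether, buffered with acetic acid so that the electron-rich phenol is not handled as its phenoxide; the MOM ether and the benzylic alcohol should be inert.

Step 12
Reactants: 17 (1S,2S)-2-[3-hydroxy-5-methoxy-4-(methoxymethoxy)phenyl]-1-(3,4,5-trimethoxyphenyl)propan-1-ol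
Product: 20 (2S,3S)-7-methoxy-6-(methoxymethoxy)-3-methyl-2-(3,4,5-trimethoxyphenyl)-2,3-dihydro-1-benzofuran-5-ol, via aryloxy(acetoxy)phenyl-λ3-iodane 18 (not isolated), via 7aH-cyclohexa-2,5-dienone tautomer 19 (not isolated)
Conditions: PhI(OAc)2 (1.0 equiv, added slowly), (CF3)2CHOH–CH2Cl2 (1:4), −30 °C
Reagents that add atoms: none
Why: Ligand exchange of the C3′ phenol at iodine(III) and loss of iodobenzene and acetate should give a phenoxonium ion with positive charge on the unsubstituted para carbon C6′ (the later C7a); the C1 hydroxyl captures it, and the 7aH-dienone 19 tautomerises to the phenol. The closest known reaction type is the hypervalent-iodine oxidation of para-unsubstituted phenols with capture by an oxygen nucleophile at the para carbon and rearomatisation (the first stage of the PhI(OAc)2/alcohol route to quinone monoketals), here intramolecular. The ring O1–C2–C3–C3a–C7a closes in a 5-exo-trig mode, the hydroxyl adding to the C5′=C6′ terminus of the quinoid cation. No stereocentre is formed and neither aldol centre belongs to the ionised system, so the trans arrangement should be kept. Site selectivity for para C6′ over the equally reachable ortho C2′ and over external attack at the MOM-bearing C4′ rests on the larger para coefficient of the cation and on the non-nucleophilic fluoroalcohol. Chemoselectivity against further oxidation of the more electron-rich product rests on slow addition of exactly one equivalent of oxidant at low temperature.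

Step 13
Reactants: 20 (2S,3S)-7-methoxy-6-(methoxymethoxy)-3-methyl-2-(3,4,5-trimethoxyphenyl)-2,3-dihydro-1-benzofuran-5-ol
Product: 21 (2S,3S)-7,7a-dimethoxy-6-(methoxymethoxy)-3-methyl-2-(3,4,5-trimethoxyphenyl)-3,7a-dihydro-1-benzofuran-5(2H)-one (both C7a epimers)
Conditions: PhI(OAc)2 (1.1 equiv), NaHCO3, MeOH, 0 °C
Reagents that add atoms: methanol, CO
Why: quinone monoketal formation by hypervalent-iodine oxidation of a para-alkoxyphenol in methanol (the chromanol-to-8a-alkoxychromanone type), methanol adding at C7a because it is para to the oxidised oxygen and stabilised by O1; the new ketal centre is not controlled and is erased in step 16.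

Step 14
Reactants: 21 (2S,3S)-7,7a-dimethoxy-6-(methoxymethoxy)-3-methyl-2-(3,4,5-trimethoxyphenyl)-3,7a-dihydro-1-benzofuran-5(2H)-one (both C7a epimers)
Product: 22 (2S,3S,5R)-7,7a-dimethoxy-6-(methoxymethoxy)-3-methyl-5-(prop-2-en-1-yl)-2-(3,4,5-trimethoxyphenyl)-2,3,5,7a-tetrahydro-1-benzofuran-5-ol (both C7a epimers)
Conditions: allylMgBr, THF, −78 °C; sat. aq NaHCO3
Reagents that add atoms: allylmagnesium bromide, C=CC[Mg]Br
Why: 1,2-addition of an allyl Grignard reagent to the carbonyl of a quinone monoketal, a standard reaction without conjugate addition; C5 is set by substrate control, the nucleophile entering on the dienone face opposite the C3 methyl group that lies over C4/C5 (giving 5R), and any 5-epimer is removed by chromatography after step 16, once C7a is sp2 again.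

Step 15
Reactants: 22 (2S,3S,5R)-7,7a-dimethoxy-6-(methoxymethoxy)-3-methyl-5-(prop-2-en-1-yl)-2-(3,4,5-trimethoxyphenyl)-2,3,5,7a-tetrahydro-1-benzofuran-5-ol (both C7a epimers)
Product: 23 (2S,3S,5R)-5,7,7a-trimethoxy-6-(methoxymethoxy)-3-methyl-5-(prop-2-en-1-yl)-2-(3,4,5-trimethoxyphenyl)-2,3,5,7a-tetrahydro-1-benzofuran (both C7a epimers)
Conditions: NaH, MeI, THF–DMF, 0 °C
Reagents that add atoms: iodomethane, CI
Why: Williamson O-methylation of the tertiary sodium alkoxide at 0 °C, expected to outrun allyl shifts of the bis-allylic alkoxide; it turns the oxygen that served as the activating phenol into the C5 methoxy group without touching the C5 configuration.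

Step 16
Reactants: 23 (2S,3S,5R)-5,7,7a-trimethoxy-6-(methoxymethoxy)-3-methyl-5-(prop-2-en-1-yl)-2-(3,4,5-trimethoxyphenyl)-2,3,5,7a-tetrahydro-1-benzofuran (both C7a epimers)
Product: 24 (2S,3S,5R)-5,7-dimethoxy-3-methyl-5-(prop-2-en-1-yl)-2-(3,4,5-trimethoxyphenyl)-3,5-dihydro-1-benzofuran-6(2H)-one
Conditions: PPTS (cat.), CH2Cl2, 0 °C → rt
Reagents that add atoms: none
Why: Stork–Danheiser-type vinylogous ketal cleavage, in which acid ionises the C7a mixed ketal to a cation delocalised over O1–C7a–C7–C6–O and the MOM group leaves the C6 oxygen as dimethoxymethane; this should unveil the C6 ketone and the C7=C7a enol ether, converge both C7a epimers and leave C2, C3 and C5 untouched.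

## Compound list

1 | 5-hydroxyvanillin (3,4-dihydroxy-5-methoxybenzaldehyde) | COc1cc(C=O)cc(O)c1O | starting material
2 | 3-hydroxy-5-methoxy-4-(methoxymethoxy)benzaldehyde | COCOc1c(O)cc(C=O)cc1OC | intermediate
3 | 3-methoxy-4-(methoxymethoxy)-5-[(triisopropylsilyl)oxy]benzaldehyde | COCOc1c(OC)cc(C=O)cc1O[Si](C(C)C)(C(C)C)C(C)C | intermediate
4 | 5-ethenyl-1-methoxy-2-(methoxymethoxy)-3-[(triisopropylsilyl)oxy]benzene | C=Cc1cc(OC)c(OCOC)c(O[Si](C(C)C)(C(C)C)C(C)C)c1 | intermediate
5 | 9-{2-[3-methoxy-4-(methoxymethoxy)-5-(triisopropylsilyloxy)phenyl]ethyl}-9-borabicyclo[3.3.1]nonane (formed and consumed in step 4) | COCOc1c(OC)cc(CCB2C3CCCC2CCC3)cc1O[Si](C(C)C)(C(C)C)C(C)C | intermediate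
6 | 2-{3-methoxy-4-(methoxymethoxy)-5-[(triisopropylsilyl)oxy]phenyl}ethan-1-ol | COCOc1c(OC)cc(CCO)cc1O[Si](C(C)C)(C(C)C)C(C)C | intermediate
7 | {3-methoxy-4-(methoxymethoxy)-5-[(triisopropylsilyl)oxy]phenyl}acetic acid | COCOc1c(OC)cc(CC(=O)O)cc1O[Si](C(C)C)(C(C)C)C(C)C | intermediate
8 | (4S)-4-benzyl-1,3-oxazolidin-2-one | O=C1N[C@@H](Cc2ccccc2)CO1 | starting material
9 | mixed anhydride of 7 with pivalic acid (formed and consumed in step 6) | COCOc1c(OC)cc(CC(=O)OC(=O)C(C)(C)C)cc1O[Si](C(C)C)(C(C)C)C(C)C | intermediate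
10 | (4S)-4-benzyl-3-({3-methoxy-4-(methoxymethoxy)-5-[(triisopropylsilyl)oxy]phenyl}acetyl)-1,3-oxazolidin-2-one | COCOc1c(OC)cc(CC(=O)N2[C@@H](Cc3ccccc3)COC2=O)cc1O[Si](C(C)C)(C(C)C)C(C)C | intermediate
11 | 3,4,5-trimethoxybenzaldehyde | COc1cc(C=O)cc(OC)c1OC | starting material
12 | (Z)-dibutylboron enolate of 10 (formed and consumed in step 7) | CCCCB(CCCC)O/C(N1[C@@H](Cc2ccccc2)COC1=O)=C\c1cc(OC)c(OCOC)c(O[Si](C(C)C)(C(C)C)C(C)C)c1 | intermediate
13 | (4S)-4-benzyl-3-[(2S,3S)-3-hydroxy-2-{3-methoxy-4-(methoxymethoxy)-5-[(triisopropylsilyl)oxy]phenyl}-3-(3,4,5-trimethoxyphenyl)propanoyl]-1,3-oxazolidin-2-one | O[C@H](c1cc(OC)c(OC)c(OC)c1)[C@@H](C(=O)N1[C@@H](Cc2ccccc2)COC1=O)c1cc(OC)c(OCOC)c(O[Si](C(C)C)(C(C)C)C(C)C)c1 | intermediate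
14 | (1S,2R)-2-{3-methoxy-4-(methoxymethoxy)-5-[(triisopropylsilyl)oxy]phenyl}-1-(3,4,5-trimethoxyphenyl)propane-1,3-diol | O[C@H](c1cc(OC)c(OC)c(OC)c1)[C@@H](CO)c1cc(OC)c(OCOC)c(O[Si](C(C)C)(C(C)C)C(C)C)c1 | intermediate
15 | (2R,3S)-3-hydroxy-2-{3-methoxy-4-(methoxymethoxy)-5-[(triisopropylsilyl)oxy]phenyl}-3-(3,4,5-trimethoxyphenyl)propyl 4-methylbenzenesulfonate | O[C@H](c1cc(OC)c(OC)c(OC)c1)[C@@H](COS(=O)(=O)c1ccc(C)cc1)c1cc(OC)c(OCOC)c(O[Si](C(C)C)(C(C)C)C(C)C)c1 | intermediate
16 | (1S,2S)-2-{3-methoxy-4-(methoxymethoxy)-5-[(triisopropylsilyl)oxy]phenyl}-1-(3,4,5-trimethoxyphenyl)propan-1-ol | O[C@H](c1cc(OC)c(OC)c(OC)c1)[C@@H](C)c1cc(OC)c(OCOC)c(O[Si](C(C)C)(C(C)C)C(C)C)c1 | intermediate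
17 | (1S,2S)-2-[3-hydroxy-5-methoxy-4-(methoxymethoxy)phenyl]-1-(3,4,5-trimethoxyphenyl)propan-1-ol | O[C@H](c1cc(OC)c(OC)c(OC)c1)[C@@H](C)c1cc(O)c(OCOC)c(OC)c1 | intermediate
18 | acetoxy(phenyl)-λ3-iodanyl ether of phenol 17, ArO–I(Ph)OAc (formed and consumed in step 12) | CC(=O)OI(c1ccccc1)Oc1cc(cc(OC)c1OCOC)[C@H](C)[C@H](O)c1cc(OC)c(OC)c(OC)c1 | intermediate
19 | (2S,3S)-7-methoxy-6-(methoxymethoxy)-3-methyl-2-(3,4,5-trimethoxyphenyl)-3,7a-dihydro-1-benzofuran-5(2H)-one, the 7aH-dienone tautomer of 20 with C7a not defined (formed and consumed in step 12) | O=C1C=C2[C@H](C)[C@@H](c3cc(OC)c(OC)c(OC)c3)OC2C(OC)=C1OCOC | intermediate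
20 | (2S,3S)-7-methoxy-6-(methoxymethoxy)-3-methyl-2-(3,4,5-trimethoxyphenyl)-2,3-dihydro-1-benzofuran-5-ol | COCOc1c(O)cc2c(c1OC)O[C@H](c1cc(OC)c(OC)c(OC)c1)[C@H]2C | intermediate
21 | (2S,3S)-7,7a-dimethoxy-6-(methoxymethoxy)-3-methyl-2-(3,4,5-trimethoxyphenyl)-3,7a-dihydro-1-benzofuran-5(2H)-one, both C7a epimers | O=C1C=C2[C@H](C)[C@@H](c3cc(OC)c(OC)c(OC)c3)OC2(OC)C(OC)=C1OCOC | intermediate
22 | (2S,3S,5R)-7,7a-dimethoxy-6-(methoxymethoxy)-3-methyl-5-(prop-2-en-1-yl)-2-(3,4,5-trimethoxyphenyl)-2,3,5,7a-tetrahydro-1-benzofuran-5-ol, both C7a epimers | C=CC[C@@]1(O)C=C2[C@H](C)[C@@H](c3cc(OC)c(OC)c(OC)c3)OC2(OC)C(OC)=C1OCOC | intermediate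
23 | (2S,3S,5R)-5,7,7a-trimethoxy-6-(methoxymethoxy)-3-methyl-5-(prop-2-en-1-yl)-2-(3,4,5-trimethoxyphenyl)-2,3,5,7a-tetrahydro-1-benzofuran, both C7a epimers | C=CC[C@@]1(OC)C=C2[C@H](C)[C@@H](c3cc(OC)c(OC)c(OC)c3)OC2(OC)C(OC)=C1OCOC | intermediate
24 | (2S,3S,5R)-5,7-dimethoxy-3-methyl-5-(prop-2-en-1-yl)-2-(3,4,5-trimethoxyphenyl)-3,5-dihydro-1-benzofuran-6(2H)-one | C=CC[C@@]1(OC)C=C2C(=C(OC)C1=O)O[C@H](c1cc(OC)c(OC)c(OC)c1)[C@H]2C | target

## Step count and risks

Total: 16 steps. Longest linear sequence: 16 steps (1 → 24); 8 and 11 are purchased.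

**Step 14.** What may go wrong: low facial selectivity in the addition to the C5 carbonyl. Allylmagnesium halides discriminate poorly between faces, the only bias is the remote C3 methyl group, and the two C7a epimers of 21 need not behave alike, so much 5-epimer may form. Fallback: reagent control in place of substrate control. Starting from 21, the ketone is allylated with an enantiopure B-allyl-10-phenyl-9-borabicyclo[3.3.2]decane, the antipode being the one whose closed transition state delivers allyl to the face opposite the C3 methyl group. Amino-alcohol work-up then returns to the route at 22. No compound outside the list is made (F0).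

**Step 12.** What may go wrong: the product 20, a hydroquinone mono-ether, is oxidised by the iodane faster than 17 is consumed, so isolated 20 is lost to over-oxidation; some capture at the ortho carbon C2′ may add to this. Fallback: the oxidation is no longer arrested at the phenol. Starting from 17, the cyclisation is run as above and, without isolation, methanol, NaHCO3 and a second equivalent of PhI(OAc)2 are added. Compound 20 and any C7a cation already formed by over-oxidation are then both collected as the ketal 21, where the route is rejoined. No compound outside the list is made (F0).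

**Step 16.** What may go wrong: under acid the tertiary, doubly allylic C5 methyl ether ionises in competition with the C7a ketal (allyl migration and rearomatisation), or the cyclic ketal opens at O1 instead of releasing the MOM group. Fallback: the C6 carbonyl is brought in at the quinone stage, so that no cationic unmasking is needed. Starting from 20, HCl (cat.) in MeOH removes the MOM group and should give the catechol (2S,3S)-7-methoxy-3-methyl-2-(3,4,5-trimethoxyphenyl)-2,3-dihydro-1-benzofuran-5,6-diol F1. Ag2O in Et2O oxidises it to the o-quinone (2S,3S)-7-methoxy-3-methyl-2-(3,4,5-trimethoxyphenyl)-2,3-dihydro-1-benzofuran-5,6-dione F2. Allylmagnesium bromide at −78 °C adds to the C5 carbonyl, because the C6 carbonyl is deactivated as a vinylogous ester of O1, and should give the o-quinol (2S,3S,5R)-5-hydroxy-7-methoxy-3-methyl-5-(prop-2-en-1-yl)-2-(3,4,5-trimethoxyphenyl)-3,5-dihydro-1-benzofuran-6(2H)-one F3. Methyl triflate with 2,6-di-tert-butyl-4-methylpyridine methylates the tertiary hydroxyl and returns to the route at 24.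

## Further compounds

F0 | step 14 | none | none
F0 | step 12 | none | none
F1 | step 16 | (2S,3S)-7-methoxy-3-methyl-2-(3,4,5-trimethoxyphenyl)-2,3-dihydro-1-benzofuran-5,6-diol | Oc1c(O)cc2c(c1OC)O[C@H](c1cc(OC)c(OC)c(OC)c1)[C@H]2C
F2 | step 16 | (2S,3S)-7-methoxy-3-methyl-2-(3,4,5-trimethoxyphenyl)-2,3-dihydro-1-benzofuran-5,6-dione | O=C1C=C2[C@H](C)[C@@H](c3cc(OC)c(OC)c(OC)c3)OC2=C(OC)C1=O
F3 | step 16 | (2S,3S,5R)-5-hydroxy-7-methoxy-3-methyl-5-(prop-2-en-1-yl)-2-(3,4,5-trimethoxyphenyl)-3,5-dihydro-1-benzofuran-6(2H)-one | C=CC[C@@]1(O)C=C2C(=C(OC)C1=O)O[C@H](c1cc(OC)c(OC)c(OC)c1)[C@H]2C
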